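## Assumptions
- The tiglate is (E). The ylidene in the target is (E) (C4 cis to C7, the ring-embedded geometry); the elimination in Step 8 gives the open-chain (Z) isomer, which is converted to (E) in situ in Step 10.
- C8 and C10 are assumed to be set by macrocyclic substrate control from the C4 quaternary centre. C10 is α to a ketone and can be equilibrated if needed.
- Photooxygenation of linalool gives regioisomeric hydroperoxides, and the unwanted tertiary one is discarded.

## Retrosynthetic overview
1. The target is the bridged methyl ketal, formed last by acid-catalysed transannular ketalization (C1 ketone, C4–OH, MeOH) of the C8 tiglate of the 10-membered hydroxy-keto carbocycle.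
2. That carbocycle comes from photoredox ketyl–olefin macrocyclization (C8–C9). The C8 aldehyde on the butenolide adds to the isopropenyl ketone, with in-situ sensitized Z→E isomerization of the ylidene. This gives the 10-membered ring and sets C8–OH and C10–Me.
3. The (Z)-ylidene butenolide aldehyde comes from a vinylogous Mukaiyama aldol and dehydration of a protected 4-formylbutenolide with a linalool-derived chiral α-hydroxy aldehyde.
4. The aldehyde comes from (R)-linalool by ene-oxygenation, Kornblum–DeLaMare oxidation and vinyl cleavage; this is the only chiral starting material and fixes C4. The butenolide comes from 3,4-dibromofuranone by Stille coupling, Suzuki coupling and ozonolysis/acetalization.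
5. Ring order: butenolide (pre-formed), then the 10-membered carbocycle, then the oxa-bridged THF.

## Route

**Step 1**
Reactants: **1** (3R)-3,7-dimethylocta-1,6-dien-3-ol [(R)-linalool]
Product: **2** (3R)-6-hydroperoxy-3,7-dimethylocta-1,7-dien-3-ol (C6 epimer mixture)
Conditions: O2, rose bengal (1 mol%), visible light, CH2Cl2, 0 °C; chromatography removes the tertiary allylic hydroperoxide regioisomer
Reagents that add atoms: O2 (O=O)
Why: Schenck singlet-oxygen ene reaction on the trisubstituted alkene converts the prenyl terminus into CH(OOH)–C(Me)=CH2. The vinyl group and C4 are untouched, and the new C–OOH stereocentre is destroyed in Step 2.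

**Step 2**
Reactants: **2**
Product: **3** (6R)-6-hydroxy-2,6-dimethylocta-1,7-dien-3-one
Conditions: Ac2O (1.5 equiv), Et3N (3 equiv), CH2Cl2, 0 °C to rt (no DMAP, so the tertiary alcohol stays free)
Reagents that add atoms: none
Why: Kornblum–DeLaMare dehydration (O-acylation of the hydroperoxide, then E2) turns the secondary hydroperoxide into the isopropenyl ketone (C1 ketone, C9=C10). C4 is not involved.

**Step 3**
Reactants: **3**
Product: **4** (2R)-2-hydroxy-2,6-dimethyl-5-oxohept-6-enal
Conditions: OsO4 (2 mol%), NaIO4 (4 equiv), 2,6-lutidine (2 equiv), dioxane/H2O 3:1, rt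
Reagents that add atoms: sodium periodate, [Na+].[O-]I(=O)(=O)=O (stoichiometric oxygen source for the new C=O; OsO4, O=[Os](=O)(=O)=O, is catalytic and not retained)
Why: Lemieux–Johnson cleavage, CH=CH2 → CH=O with loss of CH2O, is selective for the unhindered monosubstituted vinyl group over the electron-poor α-methyl enone. It gives the C5 aldehyde and leaves the quaternary C4 untouched.

**Step 4**
Reactants: **5** 3,4-dibromofuran-2(5H)-one; **6** tributyl(vinyl)stannane
Product: **7** 3-bromo-4-vinylfuran-2(5H)-one
Conditions: Pd(PPh3)4 (5 mol%), toluene, 90 °C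
Reagents that add atoms: tributyl(vinyl)stannane, C=C[Sn](CCCC)(CCCC)CCCC (supplies vinyl)
Why: Stille coupling occurs at the more reactive β-bromide (C4) of the dihalo-enoate and leaves C3–Br for Step 5.

**Step 5**
Reactants: **7**; **8** potassium (acetoxymethyl)trifluoroborate
Product: **9** (2-oxo-4-vinyl-2,5-dihydrofuran-3-yl)methyl acetate
Conditions: Pd(OAc)2 (5 mol%), RuPhos (10 mol%), K2CO3 (3 equiv), toluene/H2O 10:1, 85 °C
Reagents that add atoms: CC(=O)OC[B-](F)(F)F.[K+] (supplies CH2OAc)
Why: Suzuki–Miyaura coupling of the vinyl bromide with an acyloxymethyl trifluoroborate installs the C13 acetoxymethyl group.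

**Step 6**
Reactants: **9**
Product: **10** [4-(dimethoxymethyl)-2-oxo-2,5-dihydrofuran-3-yl]methyl acetate
Conditions: (i) O3, CH2Cl2/MeOH 4:1, −78 °C; (ii) Me2S, −78 °C to rt; (iii) HC(OMe)3 (5 equiv), PPTS (10 mol%), MeOH, rt
Reagents that add atoms: ozone [O-][O+]=O; trimethyl orthoformate COC(OC)OC; methanol CO
Why: Ozonolysis cleaves the terminal vinyl group; the tetrasubstituted electron-poor butenolide alkene survives. The telescoped acetalization masks the new aldehyde so it cannot interfere with the silyl dienol ether chemistry of Step 7.

**Step 7**
Reactants: **10**; **4**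
Product: **11** [4-(dimethoxymethyl)-5-(1,2-dihydroxy-2,6-dimethyl-5-oxohept-6-en-1-yl)-2-oxo-2,5-dihydrofuran-3-yl]methyl acetate (C4 R; C5/C6 an unresolved mixture that is destroyed in Step 8)
Conditions: (i) TMSOTf (1.2 equiv), Et3N (1.5 equiv), CH2Cl2, 0 °C (silyl dienol ether); (ii) add **4**, MgBr2·OEt2 (1.5 equiv), −78 to −20 °C; (iii) aq. NH4Cl/THF workup to remove TMS groups
Reagents that add atoms: none
Why: Vinylogous Mukaiyama aldol occurs at the γ-carbon of the 2-silyloxyfuran. The mild chelating Lewis acid activates the α-hydroxy aldehyde over the acetal and enone, and C4 is not touched.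

**Step 8**
Reactants: **11**
Product: **12** (Z)-γ-ylidene butenolide acetal
Conditions: MsCl (1.5 equiv), Et3N (4 equiv), CH2Cl2, −20 °C; then DBU (3 equiv), 0 °C to rt
Reagents that add atoms: none
Why: Selective mesylation of the secondary alcohol is followed by E1cB elimination through the acidic γ-H. This gives the thermodynamic (Z)-γ-ylidene butenolide, with the side chain cis to the lactone O because of the bulky β-acetal. C4 is unchanged.

**Step 9**
Reactants: **12**
Product: **13** (Z)-γ-ylidene butenolide aldehyde (C8 aldehyde)
Conditions: PPTS (20 mol%), acetone/H2O 10:1, 50 °C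
Reagents that add atoms: water, O
Why: Mild acid transacetalization and hydrolysis unmask the conjugated aldehyde; the enol lactone, ketone and tertiary alcohol survive.

**Step 10**
Reactants: **13**
Product: **14** 10-membered hydroxy-keto carbocycle (C8–OH, C10–Me, C1 ketone, C4–OH, E-ylidene)
Conditions: [Ir(dF(CF3)ppy)2(dtbbpy)]PF6 (2 mol%), Hantzsch ester (2 equiv), La(OTf)3 (0.5 equiv), MeCN (1 mM, syringe-pump addition over 10 h), blue LEDs, 25 °C
Reagents that add atoms: none (Hantzsch ester, CCOC(=O)C1=C(C)NC(C)=C(C1)C(=O)OCC, donates only H)
Why: Proposed new method: the excited Ir catalyst acts in two roles. (i) As a triplet sensitizer it equilibrates the (Z)- and (E)-ylidene butenolides. Only the (E) isomer, with the C4 chain cis to C7, can reach the isopropenyl ketone, and ring closure drains it (Curtin–Hammett). (ii) Reductive quenching by Hantzsch ester gives Ir(II), which reduces the La-bound aldehyde to a ketyl radical. The ketyl adds to the terminal CH2 of the α-methyl enone (polarity matched, 10-endo) to form C8–C9, and the tertiary α-keto radical is reduced and protonated at C10. C8 and C10 are set by the conformation of the closing transition state, biased by the C4 quaternary centre. If the wrong C10 epimer forms, mild base (DBU) equilibrates it because C10 is α to the ketone. The closest known reactions are photoredox Lewis-acid ketyl–olefin couplings forming small rings and triplet-sensitized E/Z isomerization of alkylidene lactones.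

**Step 11**
Reactants: **14**; **15** tiglic acid
Product: **16** C8 tiglate of **14**
Conditions: tiglic acid, 2,4,6-Cl3C6H2COCl, Et3N, toluene, rt; then **14**, DMAP (2 equiv)
Reagents that add atoms: tiglic acid, C/C=C(\C)C(=O)O
Why: Yamaguchi esterification acylates the secondary C8–OH; the tertiary C4–OH is too hindered to react. The (E)-tiglate geometry is retained.

**Step 12**
Reactants: **16**
Product: **17** Vernolide-B
Conditions: CSA (10 mol%), MeOH (10 equiv), HC(OMe)3 (5 equiv), CH2Cl2, 25 °C
Reagents that add atoms: methanol CO; trimethyl orthoformate COC(OC)OC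
Why: Acid-catalysed transannular hemiketalization of the C1 ketone by C4–OH, followed by methanolysis, gives the bridged methyl ketal; orthoformate removes water. The cis (E) ring alkene already present in **16** allows the oxa-bridge. C1 is set by the bicyclo[6.2.1] bridgehead constraint relative to C4, and C4, C8 and C10 are not affected.

## Compound list
1 | (3R)-3,7-dimethylocta-1,6-dien-3-ol, (R)-linalool | C=C[C@](C)(O)CCC=C(C)C | starting material
2 | (3R)-6-hydroperoxy-3,7-dimethylocta-1,7-dien-3-ol (C6 epimer mixture) | C=C[C@](C)(O)CCC(OO)C(C)=C | intermediate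
3 | (6R)-6-hydroxy-2,6-dimethylocta-1,7-dien-3-one | C=C[C@](C)(O)CCC(=O)C(C)=C | intermediate
4 | (2R)-2-hydroxy-2,6-dimethyl-5-oxohept-6-enal | O=C[C@](C)(O)CCC(=O)C(C)=C | intermediate
5 | 3,4-dibromofuran-2(5H)-one | O=C1OCC(Br)=C1Br | starting material
6 | tributyl(vinyl)stannane | C=C[Sn](CCCC)(CCCC)CCCC | starting material
7 | 3-bromo-4-vinylfuran-2(5H)-one | O=C1OCC(C=C)=C1Br | intermediate
8 | potassium (acetoxymethyl)trifluoroborate | CC(=O)OC[B-](F)(F)F.[K+] | starting material
9 | (2-oxo-4-vinyl-2,5-dihydrofuran-3-yl)methyl acetate | CC(=O)OCC1=C(C=C)COC1=O | intermediate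
10 | [4-(dimethoxymethyl)-2-oxo-2,5-dihydrofuran-3-yl]methyl acetate | CC(=O)OCC1=C(C(OC)OC)COC1=O | intermediate
11 | aldol adduct of 10 and 4 (C4 R; C5/C6 mixture) | CC(=O)OCC1=C(C(OC)OC)C(C(O)[C@](C)(O)CCC(=O)C(C)=C)OC1=O | intermediate
12 | (Z)-γ-ylidene butenolide acetal | CC(=O)OCC1=C(C(OC)OC)/C(=C/[C@](C)(O)CCC(=O)C(C)=C)OC1=O | intermediate
13 | (Z)-γ-ylidene butenolide aldehyde | CC(=O)OCC1=C(C=O)/C(=C/[C@](C)(O)CCC(=O)C(C)=C)OC1=O | intermediate
14 | 10-membered hydroxy-keto carbocycle (4R,8S,10R; E-ylidene) | O[C@H]1C[C@@H](C)C(=O)CC[C@@](C)(O)/C=C2/OC(=O)C(COC(C)=O)=C12 | intermediate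
15 | tiglic acid, (E)-2-methylbut-2-enoic acid | C/C=C(\C)C(=O)O | starting material
16 | C8 tiglate of 14 | C/C=C(\C)C(=O)O[C@H]1C[C@@H](C)C(=O)CC[C@@](C)(O)/C=C2/OC(=O)C(COC(C)=O)=C12 | intermediate
17 | Vernolide-B | C/C=C(\C)C(=O)O[C@H]1C[C@@H](C)[C@]2(OC)CC[C@](C)(/C=C3/OC(=O)C(COC(C)=O)=C31)O2 | target

## Totals
- Total steps: 12, of which Steps 4–6 form the convergent butenolide branch.
- Longest linear sequence: 9 steps from (R)-linalool (Steps 1, 2, 3, 7, 8, 9, 10, 11, 12).

## Three steps most likely to fail
1. **Step 10, photoredox ketyl–olefin macrocyclization with in-situ Z→E isomerization (proposed new).**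
   - Risks: the delocalized ketyl may couple at the butenolide α-carbon (C11) instead of C8, the butenolide may be over-reduced, the photostationary E fraction may be low, or C8/C10 selectivity may be poor.
   - Fallback (known chemistry, different mechanism): first isomerize **13** to the E-rich mixture with thioxanthone sensitization (405 nm) and separate it. Then close the ring by SmI2/HMPA/t-BuOH ketyl–enone cyclization at −78 °C, a metal-reductant closure known for medium rings.
2. **Step 12, transannular methyl ketalization.**
   - Risks: the stable hemiketal does not convert to the methyl ketal, the tertiary C4–O ionizes under acid and erodes C4, or the enol lactone is methanolysed.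
   - Fallback (changes approach): swap the order of the last two steps. Ketalize **14** first, with the free C8–OH as the only other nucleophile, and acylate C8–OH with tiglic acid under Yamaguchi conditions afterwards.
3. **Step 7, vinylogous Mukaiyama aldol.**
   - Risks: the silyl dienol ether may add to the enone or acetal instead of the hindered α-quaternary aldehyde, or the acetal may ionize with TMSOTf.
   - Fallback (changes approach): install the ylidene by Horner–Wadsworth–Emmons olefination of **4** with the γ-diethylphosphonate of **10**, made by NBS bromination and Arbuzov reaction. This bypasses the silyl dienol ether and the aldol/dehydration sequence.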